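The plan builds ring A last, from a 2-pyrone. Ring A carries only the ethylene bridge and a methoxy group, in a 1,3 relationship. This is the C6/C4 pattern of 4-methoxy-6-methyl-2-pyrone, so only the O1–C2 lactone bridge must be traded for two CH carbons. The precursor is a 6-(2-arylethyl)-4-methoxy-2-pyrone that already holds rings B, C and D as benzyl ethers. It is heated with ethynyl 4-tolyl sulfone: bonds form at C3 and C6, CO2 leaves, and the benzene ring appears in one operation. The sulfonyl group, needed only to activate the alkyne, is then removed reductively and the benzyl ethers are hydrogenolysed.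

Key step: step 8

Remark: the target has no stereocentre. The stilbene of step 2 is carried on as an E/Z mixture, and the two bridgehead centres of the transient racemic lactone of step 8 vanish on aromatisation.

Step 1
Reactants: 1 2,5-dihydroxybenzaldehyde
Product: 2 2,5-bis(benzyloxy)benzaldehyde
Conditions: BnBr (2.4 equiv), K2CO3, DMF, 60 °C
Reagents that add atoms: benzyl bromide, BrCc1ccccc1
Why: Williamson ether synthesis, in which both phenoxides (the hydrogen-bonded 2-OH included, thanks to DMF and gentle heat) displace bromide by SN2 and the aldehyde is untouched.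

Step 2
Reactants: 2 2,5-bis(benzyloxy)benzaldehyde; 3 (4-bromobenzyl)triphenylphosphonium bromide
Product: 5 1,4-bis(benzyloxy)-2-[2-(4-bromophenyl)ethenyl]benzene (E/Z mixture), via phosphorus ylide 4 (not isolated)
Conditions: KOtBu, THF, 0 °C to rt
Reagents that add atoms: none
Why: Wittig olefination of a non-enolisable aromatic aldehyde by a semi-stabilised benzylic ylide is dependable, and the alkene geometry is irrelevant because the double bond is saturated in step 3.

Step 3
Reactants: 5 1,4-bis(benzyloxy)-2-[2-(4-bromophenyl)ethenyl]benzene (E/Z mixture)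
Product: 6 1,4-bis(benzyloxy)-2-[2-(4-bromophenyl)ethyl]benzene (ring C–D bromide)
Conditions: TsNHNH2, NaOAc, DME–H2O, reflux
Reagents that add atoms: none
Why: Diimide reduction passes two hydrogen atoms to the C=C bond through a cyclic transition state and, unlike catalytic hydrogenation, cannot touch the aryl bromide or the benzyl ethers.

Step 4
Reactants: 6 1,4-bis(benzyloxy)-2-[2-(4-bromophenyl)ethyl]benzene; 7 4-(benzyloxy)-3-hydroxybenzaldehyde
Product: 8 4-(benzyloxy)-3-(4-{2-[2,5-bis(benzyloxy)phenyl]ethyl}phenoxy)benzaldehyde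
Conditions: CuI (10 mol %), N,N-dimethylglycine·HCl (30 mol %), Cs2CO3, 1,4-dioxane, 100 °C, Ar
Reagents that add atoms: none
Why: Ligand-accelerated Ullmann diaryl ether synthesis joins the copper phenoxide of 7 to the aryl bromide to form the ring B–O–ring C bond, and the non-enolisable aldehyde and the benzyl ethers are inert to carbonate in dry dioxane.

Step 5
Reactants: 8 4-(benzyloxy)-3-(4-{2-[2,5-bis(benzyloxy)phenyl]ethyl}phenoxy)benzaldehyde
Product: 9 [4-(benzyloxy)-3-(4-{2-[2,5-bis(benzyloxy)phenyl]ethyl}phenoxy)phenyl]methanol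
Conditions: NaBH4, THF–MeOH, 0 °C
Reagents that add atoms: none
Why: Borohydride reduction of an aromatic aldehyde to the primary benzylic alcohol is fast and leaves every ether in place.

Step 6
Reactants: 9 [4-(benzyloxy)-3-(4-{2-[2,5-bis(benzyloxy)phenyl]ethyl}phenoxy)phenyl]methanol
Product: 10 1-(benzyloxy)-4-(bromomethyl)-2-(4-{2-[2,5-bis(benzyloxy)phenyl]ethyl}phenoxy)benzene
Conditions: PBr3, CH2Cl2, 0 °C
Reagents that add atoms: phosphorus tribromide, BrP(Br)Br
Why: PBr3 bromination (phosphite ester formation, then SN2 displacement by bromide) is rapid for a para-alkoxybenzylic alcohol at 0 °C, and the bromide is used at once without storage.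

Step 7
Reactants: 10 1-(benzyloxy)-4-(bromomethyl)-2-(4-{2-[2,5-bis(benzyloxy)phenyl]ethyl}phenoxy)benzene; 11 4-methoxy-6-methyl-2H-pyran-2-one
Product: 13 6-{2-[4-(benzyloxy)-3-(4-{2-[2,5-bis(benzyloxy)phenyl]ethyl}phenoxy)phenyl]ethyl}-4-methoxy-2H-pyran-2-one, via lithiated pyrone 12 (not isolated)
Conditions: 11 (1.5 equiv), LiN(iPr)2 (1.4 equiv), THF–DMPU, −78 °C; then 10, −78 to −20 °C
Reagents that add atoms: none
Why: Vinylogous deprotonation of the 6-methyl group gives the delocalised dienolate 12, whose SN2 alkylation at the exocyclic carbon by benzylic halides is the established entry to 6-(2-arylethyl)-4-methoxy-2-pyrones; excess cheap pyrone and a slight deficit of base keep free amide away from 10 and hold back double alkylation.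

Step 8
Reactants: 13 6-{2-[4-(benzyloxy)-3-(4-{2-[2,5-bis(benzyloxy)phenyl]ethyl}phenoxy)phenyl]ethyl}-4-methoxy-2H-pyran-2-one; 14 ethynyl 4-tolyl sulfone
Product: 16 4-methoxy-2-{2-[4-(benzyloxy)-3-(4-{2-[2,5-bis(benzyloxy)phenyl]ethyl}phenoxy)phenyl]ethyl}phenyl 4-tolyl sulfone (tri-O-benzyl target with the sulfonyl group on ring A ortho to the bridge), via bridged lactone 15 (not isolated)
Conditions: 14 (3 equiv, in portions), BHT (cat.), 1,2-dichlorobenzene, 150–160 °C, Ar
Reagents that add atoms: none
Why: The C3=C4–C5=C6 diene of 13, made electron-rich by the C4 methoxy group and the ring oxygen, adds the electron-poor alkyne 14 in a concerted normal-electron-demand [4+2] cycloaddition to the 2-oxabicyclo[2.2.2]octadienone 15, which at this temperature expels CO2 by retro-[4+2] and aromatises irreversibly. The closest known reaction type is the Diels–Alder/decarboxylation of alkyl- and alkoxy-substituted 2-pyrones with activated alkynes such as acetylenic esters, which likewise needs strong heating. Ring A is closed intermolecularly as a six-membered carbocycle from four pyrone carbons and the two alkyne carbons, through the new bonds C3–CH and C6–C(SO2Tol). The two bridgehead stereocentres of 15 are racemic, tied to each other by the bicycle, and erased on loss of CO2, so 16 has none. Regioselectivity follows from the largest HOMO coefficient at C3 meeting the β-carbon of the alkynyl sulfone, which places sulfur ortho to the bridge and para to the methoxy group, and the opposite orientation would be harmless because it converges on 17 in step 9. Chemoselectivity is secured because the pyrone is the only diene present and all three phenols are capped as benzyl ethers, so no O–H can add to the alkynyl sulfone.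

Step 9
Reactants: 16 4-methoxy-2-{2-[4-(benzyloxy)-3-(4-{2-[2,5-bis(benzyloxy)phenyl]ethyl}phenoxy)phenyl]ethyl}phenyl 4-tolyl sulfone
Product: 17 1-(benzyloxy)-2-(4-{2-[2,5-bis(benzyloxy)phenyl]ethyl}phenoxy)-4-[2-(3-methoxyphenyl)ethyl]benzene (tri-O-benzyl target)
Conditions: Mg turnings, MeOH–THF, rt to 50 °C; aq NH4Cl
Reagents that add atoms: none
Why: Dissolving-metal reductive desulfonylation, in which the sulfone radical anion should break the crowded ring A–S bond (ortho-alkyl strain, and 4-toluenesulfinate is a better leaving group than the more electron-rich ring A sulfinate) and methanol protonates the reduced aryl fragment, while benzyl, methyl and diaryl ethers stay intact.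

Step 10
Reactants: 17 1-(benzyloxy)-2-(4-{2-[2,5-bis(benzyloxy)phenyl]ethyl}phenoxy)-4-[2-(3-methoxyphenyl)ethyl]benzene
Product: 18 2-[2-(4-{2-hydroxy-5-[2-(3-methoxyphenyl)ethyl]phenoxy}phenyl)ethyl]benzene-1,4-diol (target)
Conditions: H2 (1 atm), 10% Pd/C, EtOAc–MeOH, rt
Reagents that add atoms: none
Why: Catalytic hydrogenolysis cleaves the three benzylic C–O bonds and spares the methyl ether, the diaryl ether and the arenes; 17 is chromatographed first so that no sulfur reaches the catalyst, and the hydroquinone is handled under argon.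

Compound list
1 | 2,5-dihydroxybenzaldehyde | O=Cc1cc(O)ccc1O | starting material
2 | 2,5-bis(benzyloxy)benzaldehyde | O=Cc1cc(OCc2ccccc2)ccc1OCc1ccccc1 | intermediate
3 | (4-bromobenzyl)triphenylphosphonium bromide | Brc1ccc(C[P+](c2ccccc2)(c2ccccc2)c2ccccc2)cc1.[Br-] | starting material
4 | (4-bromobenzylidene)triphenylphosphorane (not isolated) | Brc1ccc(C=P(c2ccccc2)(c2ccccc2)c2ccccc2)cc1 | intermediate
5 | 1,4-bis(benzyloxy)-2-[2-(4-bromophenyl)ethenyl]benzene, E/Z mixture | Brc1ccc(C=Cc2cc(OCc3ccccc3)ccc2OCc2ccccc2)cc1 | intermediate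
6 | 1,4-bis(benzyloxy)-2-[2-(4-bromophenyl)ethyl]benzene | Brc1ccc(CCc2cc(OCc3ccccc3)ccc2OCc2ccccc2)cc1 | intermediate
7 | 4-(benzyloxy)-3-hydroxybenzaldehyde | O=Cc1ccc(OCc2ccccc2)c(O)c1 | starting material
8 | 4-(benzyloxy)-3-(4-{2-[2,5-bis(benzyloxy)phenyl]ethyl}phenoxy)benzaldehyde | O=Cc1ccc(OCc2ccccc2)c(Oc2ccc(CCc3cc(OCc4ccccc4)ccc3OCc3ccccc3)cc2)c1 | intermediate
9 | [4-(benzyloxy)-3-(4-{2-[2,5-bis(benzyloxy)phenyl]ethyl}phenoxy)phenyl]methanol | OCc1ccc(OCc2ccccc2)c(Oc2ccc(CCc3cc(OCc4ccccc4)ccc3OCc3ccccc3)cc2)c1 | intermediate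
10 | 1-(benzyloxy)-4-(bromomethyl)-2-(4-{2-[2,5-bis(benzyloxy)phenyl]ethyl}phenoxy)benzene | BrCc1ccc(OCc2ccccc2)c(Oc2ccc(CCc3cc(OCc4ccccc4)ccc3OCc3ccccc3)cc2)c1 | intermediate
11 | 4-methoxy-6-methyl-2H-pyran-2-one | COC1=CC(=O)OC(C)=C1 | starting material
12 | 6-(lithiomethyl)-4-methoxy-2H-pyran-2-one (not isolated) | COC1=CC(=O)OC(C[Li])=C1 | intermediate
13 | 6-{2-[4-(benzyloxy)-3-(4-{2-[2,5-bis(benzyloxy)phenyl]ethyl}phenoxy)phenyl]ethyl}-4-methoxy-2H-pyran-2-one | COC1=CC(=O)OC(CCc2ccc(OCc3ccccc3)c(Oc3ccc(CCc4cc(OCc5ccccc5)ccc4OCc4ccccc4)cc3)c2)=C1 | intermediate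
14 | ethynyl 4-tolyl sulfone | C#CS(=O)(=O)c1ccc(C)cc1 | starting material
15 | racemic 1-(2-arylethyl)-5-methoxy-7-(4-tolylsulfonyl)-2-oxabicyclo[2.2.2]octa-5,7-dien-3-one, aryl = rings B–C–D as in 13 (not isolated) | COC1=CC2(CCc3ccc(OCc4ccccc4)c(Oc4ccc(CCc5cc(OCc6ccccc6)ccc5OCc5ccccc5)cc4)c3)OC(=O)C1C=C2S(=O)(=O)c1ccc(C)cc1 | intermediate
16 | 4-methoxy-2-{2-[4-(benzyloxy)-3-(4-{2-[2,5-bis(benzyloxy)phenyl]ethyl}phenoxy)phenyl]ethyl}phenyl 4-tolyl sulfone | COc1cc(CCc2ccc(OCc3ccccc3)c(Oc3ccc(CCc4cc(OCc5ccccc5)ccc4OCc4ccccc4)cc3)c2)c(S(=O)(=O)c2ccc(C)cc2)cc1 | intermediate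
17 | 1-(benzyloxy)-2-(4-{2-[2,5-bis(benzyloxy)phenyl]ethyl}phenoxy)-4-[2-(3-methoxyphenyl)ethyl]benzene | COc1cccc(CCc2ccc(OCc3ccccc3)c(Oc3ccc(CCc4cc(OCc5ccccc5)ccc4OCc4ccccc4)cc3)c2)c1 | intermediate
18 | 2-[2-(4-{2-hydroxy-5-[2-(3-methoxyphenyl)ethyl]phenoxy}phenyl)ethyl]benzene-1,4-diol | COc1cccc(CCc2ccc(O)c(Oc3ccc(CCc4cc(O)ccc4O)cc3)c2)c1 | target

Total step count: 10. Longest linear sequence: 10 steps, from 1 to 18. Compounds 3, 7, 11 and 14 are purchased.

Steps most likely to fail

Step 8. The cycloaddition may be slower than the thermal oligomerisation of the terminal alkynyl sulfone, so the pyrone would be recovered or slowly degraded at the temperature needed. The fallback buys ring A instead of building it. It sets out from aldehyde 8 and comes back at target 18. Commercial (3-methoxybenzyl)triphenylphosphonium chloride is deprotonated with KOtBu in THF to (3-methoxybenzylidene)triphenylphosphorane F1. This ylide olefinates 8 in a Wittig reaction to 1-(benzyloxy)-2-(4-{2-[2,5-bis(benzyloxy)phenyl]ethyl}phenoxy)-4-[2-(3-methoxyphenyl)ethenyl]benzene F2 (E/Z mixture). Hydrogen over Pd/C in EtOAc–MeOH then saturates the double bond and removes the three benzyl groups in the same operation, which should give 18.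

Step 9. Electron transfer may break the tolyl–sulfur bond instead of the ring A–sulfur bond, or may stall on passivated metal. The fallback lowers sulfur to the sulfide level and removes it by hydrogenolytic desulfurisation, which does not depend on which C–S bond breaks first. It sets out from 16 and comes back at 17. LiAlH4–TiCl4 in THF (−78 °C to rt) deoxygenates the sulfone to 4-methoxy-2-{2-[4-(benzyloxy)-3-(4-{2-[2,5-bis(benzyloxy)phenyl]ethyl}phenoxy)phenyl]ethyl}phenyl 4-tolyl sulfide F3. Raney Ni in EtOH–THF then cuts both C–S bonds to give 17. Any benzyl ether lost on the nickel only anticipates step 10.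

Step 7. Metalation at C3 may compete with metalation of the methyl group, proton exchange may lead to double alkylation, and the electron-rich benzylic bromide may decay before it is captured. The fallback forms the same C–C bond by condensation instead of alkylation. It sets out from aldehyde 8, so steps 5 and 6 are not needed, and comes back at 13. Compounds 8 and 11 are condensed with Mg(OMe)2 in refluxing MeOH–THF, the vinylogous aldol condensation used for styrylpyrones. This should give 6-{(E)-2-[4-(benzyloxy)-3-(4-{2-[2,5-bis(benzyloxy)phenyl]ethyl}phenoxy)phenyl]ethenyl}-4-methoxy-2H-pyran-2-one F4. Its exocyclic disubstituted C=C bond is then saturated with diimide (TsNHNH2, NaOAc, DME–H2O, reflux). The trisubstituted, carbonyl-conjugated ring double bonds are far less reactive towards diimide and the benzyl ethers are inert, so the product should be 13.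

Further compounds
F1 | step 8 | (3-methoxybenzylidene)triphenylphosphorane | COc1cccc(C=P(c2ccccc2)(c2ccccc2)c2ccccc2)c1
F2 | step 8 | 1-(benzyloxy)-2-(4-{2-[2,5-bis(benzyloxy)phenyl]ethyl}phenoxy)-4-[2-(3-methoxyphenyl)ethenyl]benzene, E/Z mixture | COc1cccc(C=Cc2ccc(OCc3ccccc3)c(Oc3ccc(CCc4cc(OCc5ccccc5)ccc4OCc4ccccc4)cc3)c2)c1
F3 | step 9 | 4-methoxy-2-{2-[4-(benzyloxy)-3-(4-{2-[2,5-bis(benzyloxy)phenyl]ethyl}phenoxy)phenyl]ethyl}phenyl 4-tolyl sulfide | COc1cc(CCc2ccc(OCc3ccccc3)c(Oc3ccc(CCc4cc(OCc5ccccc5)ccc4OCc4ccccc4)cc3)c2)c(Sc2ccc(C)cc2)cc1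
F4 | step 7 | 6-{(E)-2-[4-(benzyloxy)-3-(4-{2-[2,5-bis(benzyloxy)phenyl]ethyl}phenoxy)phenyl]ethenyl}-4-methoxy-2H-pyran-2-one | COC1=CC(=O)OC(/C=C/c2ccc(OCc3ccccc3)c(Oc3ccc(CCc4cc(OCc5ccccc5)ccc4OCc4ccccc4)cc3)c2)=C1
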